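Which flask holds more target at the end, and what has to be true for the cooler autumn to draw level with the hotter dawn?

| flask | substrate | partner | temperature | remark | time |
|---|---|---|---|---|---|
| Monday's | 0.19 M | 0.11 M | 35 °C | run made earlier |  |
| Friday's | 0.19 M | 0.17 M | 50 °C | run made earlier |  |
| autumn | 0.19 M | 0.228 M | 40 °C |  | 10 min |
| dawn | 0.19 M | 0.228 M | 60 °C |  | 10 min |

| run | time / min | target / % |
|---|---|---|
| Monday's | 1.00 | 1 |
| Monday's | 2.00 | 1 |
| Monday's | 5.00 | 4 |
| Monday's | 12.0 | 5 |
| Friday's | 0.667 | 1 |
| Friday's | 1.33 | 0 |
| Friday's | 3.00 | 10 |
| Friday's | 8.00 | 17 |

(scatter of a reading: 2 percentage points)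

* the best flask by amount of target, in percent of the substrate charged; "all alike" if 1.5 percentage points covers them all (autumn / dawn / all alike)
* amount of target at the end, in percent of the substrate charged, autumn
* amount of target at the end, in percent of the substrate charged, dawn

- what may be going on: substrate <-> intermediate C; substrate + partner -> intermediate A; 2 partner -> self-condensation product; intermediate A -> target; intermediate C -> side product; partner + intermediate A <-> intermediate B

Autumn and dawn both charge less substrate than partner, so by the charge substrate is the limiting reagent. Its balance reads: target equals the charge minus what stands as substrate, intermediates and side product.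

My own reckoning takes the pace from the last readings, as a time constant. This is the minutes in which the whole substrate charge turns into target at a run's average pace with one equivalent of partner, that is, time times c(partner)/c(substrate), divided by the target fraction. It treats target as proportional to time and to partner. Monday's run gives 139 min and Friday's 42.1 min, each carrying the scatter of its reading. With the logarithm of this time taken as straight in temperature, autumn gets 93.3 min and dawn 19.0 min. The first of these is the filling time of autumn.

The straight figures are 12.9 % for autumn and 63.2 % for dawn. For a tie with autumn's straight figure, dawn has to keep 20.4 % of its own, with the balance placing 87.1 % of the substrate charge outside target. Dawn lies beyond both runs in temperature, so I hold its figure loosely, but I expect dawn ahead.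

The forecast names dawn, with 13 % for autumn and 38 % for dawn: "Dawn should clearly win." Its dawn figure stands below mine.

The flasks give dawn as the best, with 14.6 % in autumn and 23.1 % in dawn.

    substrate ⇌ intermediate C (K = 1.50, k = 0.166 /min, Ea = 97.0 kJ/mol, ΔH = 31.0 kJ/mol)
    substrate + partner → intermediate A (k = 0.568 /M/min, Ea = 63.0 kJ/mol)
    2 partner → self-condensation product (k = 0.236 /M/min, Ea = 73.0 kJ/mol)
    intermediate A → target (k = 0.0889 /min, Ea = 90.0 kJ/mol)
    intermediate C → side product (k = 0.245 /min, Ea = 84.0 kJ/mol)
    partner + intermediate A ⇌ intermediate B (K = 10.0 /M, k = 0.149 /M/min, Ea = 72.0 kJ/mol, ΔH = −48.0 kJ/mol)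
    (constants at 40 °C)

Autumn's filling time gave 12.9 % against the 14.6 % found. Dawn kept 36.5 % of its straight figure, above the 20.4 % reckoned for a tie, and the forecast's winner stands; its dawn figure lies 15 percentage points high. The main reason for dawn's low target is the turning of substrate into intermediate C, both ways: the dawn run without that step gives 61.9 % instead of 23.1 %.

In autumn's neighbour with 0.14 M of partner, autumn's filling time gives 7.90 %; the computed flask gives 10.4 %.

(The numbers in the tables come from a simulation with constants of no real substance, and the scatter is random.)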